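The route rests on disconnecting the butenolide between its carbonyl carbon (C10) and its α-carbon (C7), the ring-fusion carbon that also bears the cyclopropane. Because C7 and the lactone CH2 (C9) are cis on the tetrasubstituted C7=C8 alkene shared by the butenolide and the eight-membered ring, a palladium-catalysed carbonylation of an acyclic (Z)-dienyl triflate carrying a cis hydroxymethyl group inserts CO, forms the C7–C10 bond and closes the butenolide in one operation. The triflate diol comes from a β-keto γ-lactone whose ring oxygen ends as the C1 acetate oxygen. Ring-closing metathesis, cyclopropanation and a singlet-oxygen ene reaction follow.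

Key step: step 14

Remark on locants: C1 = ring carbon bearing OAc; C2 = ring CH2; C3 = ring CH(CH3); C4 and C6 = cyclopropane CH next to C3 and next to C7; C5 = cyclopropane CH2; C7 and C8 = butenolide α- and β-carbons; C9 = OCH2; C10 = lactone C=O; C11 = ring CH bearing the side chain; C12 to C16 = side chain from CH(CH3) to C(CH3)2OOH.

Remark on the chemistry: the hydroperoxide is taken to arise from the corresponding 6-methylhept-5-en-2-yl side chain by a singlet-oxygen ene reaction, and compounds 1, 2 and 9 are taken as commercial in the stated enantiomeric form.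

Step 1
Reactants: 1 (R)-citronellic acid; 2 (R)-4-benzyl-1,3-oxazolidin-2-one
Product: 4 (4R)-4-benzyl-3-[(3R)-3,7-dimethyloct-6-enoyl]-1,3-oxazolidin-2-one, via mixed pivalic anhydride 3 (not isolated)
Conditions: t-BuCOCl, Et3N, THF, −20 °C; then 2, LiCl, −20 → 23 °C
Reagents that add atoms: none
Why: N-acylation of the oxazolidinone by the mixed anhydride formed in situ (LiCl-promoted) installs the Evans auxiliary without touching the C12 centre.

Step 2
Reactants: 4 N-acyl oxazolidinone; 5 tert-butyl bromoacetate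
Product: 7 tert-butyl (3R,4R)-3-{[(4R)-4-benzyl-2-oxo-1,3-oxazolidin-3-yl]carbonyl}-4,8-dimethylnon-7-enoate, via sodium (Z)-enolate 6 (not isolated)
Conditions: NaN(SiMe3)2, THF, −78 °C; then 5, −78 → −40 °C
Reagents that add atoms: none
Why: Evans asymmetric alkylation, in which the chelated (Z)-enolate is alkylated on the face opposite the benzyl group of the (R)-auxiliary, sets C11 (R in 7, the 11S centre of the target) under auxiliary control irrespective of C12.

Step 3
Reactants: 7 alkylated imide
Product: 8 tert-butyl (3R,4R)-3-[(ethylsulfanyl)carbonyl]-4,8-dimethylnon-7-enoate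
Conditions: EtSH, n-BuLi, THF, 0 °C
Reagents that add atoms: ethanethiol (used as LiSEt), CCS
Why: Transthioesterification by lithium ethanethiolate cleaves the hindered imide at the exocyclic carbonyl, leaves the tert-butyl ester and C11 untouched and returns auxiliary 2.

Step 4
Reactants: 9 methyl (2R)-3-hydroxy-2-methylpropanoate
Product: 10 methyl (2R)-3-[(tert-butyldimethylsilyl)oxy]-2-methylpropanoate
Conditions: TBSCl, imidazole, CH2Cl2, 23 °C
Reagents that add atoms: tert-butyldimethylsilyl chloride, CC(C)(C)[Si](C)(C)Cl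
Why: Standard silylation masks the primary alcohol during reduction and olefination.

Step 5
Reactants: 10 silyl ether ester
Product: 11 (2R)-3-[(tert-butyldimethylsilyl)oxy]-2-methylpropanal
Conditions: i-Bu2AlH (1.05 equiv), CH2Cl2, −78 °C
Reagents that add atoms: none
Why: Half-reduction of the ester stops at the aldehyde through the tetrahedral aluminate that is stable at −78 °C, and the α-centre is not epimerised at this temperature.

Step 6
Reactants: 11 aldehyde
Product: 12 tert-butyldimethyl{[(2S)-2-methylbut-3-en-1-yl]oxy}silane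
Conditions: Ph3PCH3Br, KN(SiMe3)2, THF, −78 → 0 °C
Reagents that add atoms: methylenetriphenylphosphorane (from methyltriphenylphosphonium bromide), C=P(c1ccccc1)(c1ccccc1)c1ccccc1
Why: Wittig methylenation with the non-stabilised ylide creates the vinyl group that becomes C4 without racemising the adjacent centre (the later C3).

Step 7
Reactants: 12 silyl ether
Product: 13 (3S)-4-bromo-3-methylbut-1-ene
Conditions: Ph3PBr2, CH2Cl2, 0 → 23 °C
Reagents that add atoms: dibromotriphenylphosphorane, BrP(Br)(c1ccccc1)(c1ccccc1)c1ccccc1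
Why: Ph3PBr2 converts a primary silyl ether directly into the bromide by SN2 displacement at the CH2 carbon, so the stereocentre is not involved.

Step 8
Reactants: 8 thioester; 13 bromide
Product: 16 tert-butyl (3R,4R)-4,8-dimethyl-3-[(3R)-3-methylpent-4-enoyl]non-7-enoate, via Grignard reagent 14 (not isolated), via alkylzinc chloride 15 (not isolated)
Conditions: 13, Mg, THF, 23 °C; ZnCl2, 0 °C; then 8, PdCl2(PPh3)2 (5 mol %), PhMe, 23 °C
Reagents that add atoms: none
Why: Fukuyama coupling of the alkylzinc reagent (made at once from the Grignard reagent to avoid homoallyl rearrangement) with the thioester gives the ketone without over-addition, attack on the tert-butyl ester or epimerisation at C11.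

Step 9
Reactants: 16 ketone
Product: 18 (4R,5R)-4-[(2R)-6-methylhept-5-en-2-yl]-5-[(2R)-2-methylbut-3-en-1-yl]oxolan-2-one, via hydroxy ester 17 (not isolated)
Conditions: (S)-2-methyl-CBS-oxazaborolidine, catecholborane, PhMe, −78 → −40 °C; then t-BuOK (0.2 equiv), THF, 0 °C
Reagents that add atoms: none
Why: CBS reduction under reagent control (ketone bound with the branched C11 side as the large group) sets the 1R carbinol, and the alkoxide then displaces tert-butoxide intramolecularly to give the trans-4,5-disubstituted γ-lactone.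

Step 10
Reactants: 18 lactone; 19 (E)-but-2-enal
Product: 21 (4S,5R)-3-[(2E)-1-hydroxybut-2-en-1-yl]-4-[(2R)-6-methylhept-5-en-2-yl]-5-[(2R)-2-methylbut-3-en-1-yl]oxolan-2-one (diastereomers at C8 and C7), via lithium enolate 20 (not isolated)
Conditions: LiN(i-Pr)2, THF, −78 °C; then 19, −78 °C; AcOH
Reagents that add atoms: none
Why: Aldol addition of the lactone lithium enolate (C8) occurs 1,2 to the enal at −78 °C; the two new centres at C8 and C7 need no control because both become sp2 in steps 11 and 12.

Step 11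
Reactants: 21 aldol adduct
Product: 22 (4S,5R)-3-[(2E)-but-2-enoyl]-4-[(2R)-6-methylhept-5-en-2-yl]-5-[(2R)-2-methylbut-3-en-1-yl]oxolan-2-one
Conditions: Dess–Martin periodinane, CH2Cl2, 23 °C
Reagents that add atoms: none
Why: Dess–Martin oxidation of the allylic alcohol gives the β-keto lactone under non-basic conditions that avoid Michael self-condensation.

Step 12
Reactants: 22 β-keto lactone
Product: 24 (1Z,2E)-1-{(4S,5R)-4-[(2R)-6-methylhept-5-en-2-yl]-5-[(2R)-2-methylbut-3-en-1-yl]-2-oxooxolan-3-ylidene}but-2-en-1-yl trifluoromethanesulfonate, via sodium (Z)-enolate 23 (not isolated)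
Conditions: NaH, THF, 0 °C; then PhNTf2, 0 → 23 °C
Reagents that add atoms: N-phenylbis(trifluoromethanesulfonimide), O=S(=O)(N(c1ccccc1)S(=O)(=O)C(F)(F)F)C(F)(F)F
Why: O-sulfonylation of the sodium-chelated enolate, in which the enolate oxygen is held cis to the lactone carbonyl, gives the (Z)-enol triflate regiospecifically at C7.

Step 13
Reactants: 24 enol triflate lactone
Product: 26 (2E,4Z,6S,7R,9R)-7-hydroxy-5-(hydroxymethyl)-9-methyl-6-[(2R)-6-methylhept-5-en-2-yl]undeca-2,4,10-trien-4-yl trifluoromethanesulfonate, via lactol 25 (not isolated)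
Conditions: i-Bu2AlH (4 equiv), CH2Cl2, −78 → 0 °C
Reagents that add atoms: none
Why: i-Bu2AlH reduces the lactone 1,2 to the lactol and, after ring opening, the enal to the allylic alcohol, which frees C9–OH and C1–OH while the enol triflate survives, as is known for β-triflyloxy enoates.

Step 14
Reactants: 26 triflate diol
Product: 27 4-[(3R,5R,6S,7R)-5-hydroxy-3,7,11-trimethyldodeca-1,10-dien-6-yl]-3-[(1E)-prop-1-en-1-yl]furan-2(5H)-one
Conditions: Pd(PPh3)4 (10 mol %), CO (1 atm), n-Bu3N, LiCl, MeCN, 65 °C
Reagents that add atoms: carbon monoxide, [C-]#[O+]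
Why: Zerovalent palladium inserts into the C7–OTf bond with retention of the Z geometry and migratory insertion of CO forges the C7–C10 bond; the C9 hydroxyl, held cis and coplanar on C8, then captures the acylpalladium (or, through the chelated palladium alkoxide, forms an alkoxycarbonyl that reductively eliminates onto C7) while n-Bu3N takes up TfOH. The closest known reaction type is the palladium-catalysed carbonylative lactonisation of (Z)-3-hydroxyalkenyl triflates and halides to butenolides. The butenolide ring closes by a 5-exo-trig acyl substitution at the acylpalladium carbon. No stereocentre is created, C1, C3, C11 and C12 are remote from the reacting atoms and the C7=C8 geometry is locked into the new ring. The step needs capture by the primary allylic C9–OH instead of the secondary C1–OH (which would give a six-membered lactone); the Z geometry, the five-membered transition state and the lower hindrance at C9 secure this, and base-mediated translactonisation to the more stable butenolide acts as a funnel.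

Step 15
Reactants: 27 hydroxy butenolide
Product: 28 (3R,5R,6S,7R)-3,7,11-trimethyl-6-{5-oxo-4-[(1E)-prop-1-en-1-yl]-2,5-dihydrofuran-3-yl}dodeca-1,10-dien-5-yl acetate
Conditions: Ac2O, pyridine, DMAP (cat.), CH2Cl2, 23 °C
Reagents that add atoms: acetic anhydride, CC(=O)OC(C)=O
Why: Standard acetylation of the only hydroxyl installs the C1 acetate with retention.

Step 16
Reactants: 28 acetate
Product: 29 (4S,5R,7R,8Z)-7-methyl-4-[(2R)-6-methylhept-5-en-2-yl]-1-oxo-1,3,4,5,6,7-hexahydrocycloocta[c]furan-5-yl acetate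
Conditions: second-generation Hoveyda–Grubbs catalyst (10 mol %), PhMe (1 mM), 80 °C
Reagents that add atoms: none
Why: Ring-closing metathesis between the C4 vinyl group and the propenyl group on C7 closes the eight-membered ring with loss of propene, the Z C7=C8 alkene of the butenolide holding both arms on one side and the ring size enforcing a cis C4=C6 alkene.

Step 17
Reactants: 29 cyclooctadiene-fused butenolide
Product: 30 the C4–C6 cyclopropane of 29 (1R,3R,4S,6S,11S,12R in the locants of the remark; side chain (2R)-6-methylhept-5-en-2-yl)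
Conditions: CH2N2, Pd(OAc)2 (5 mol %), Et2O, 0 °C
Reagents that add atoms: diazomethane, C=[N+]=[N-]
Why: Palladium-catalysed methylene transfer from diazomethane reacts with the cis-disubstituted C4=C6 alkene and leaves the tetrasubstituted and trisubstituted alkenes alone; delivery anti to the allylic C3 methyl group sets C4 and C6, with the cis ring fusion following from the cis alkene.

Step 18
Reactants: 30 cyclopropane
Product: 31 CNP0205234.1, the target hydroperoxide
Conditions: O2, tetraphenylporphyrin (cat.), visible light, CH2Cl2, 0 °C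
Reagents that add atoms: dioxygen (as singlet oxygen), O=O
Why: Schenck ene reaction, in which singlet oxygen attacks only the electron-rich trisubstituted side-chain alkene and abstraction of an allylic hydrogen from C14 gives the tertiary hydroperoxide with the E C14=C15 alkene, to be separated from the regioisomeric secondary hydroperoxide.

Compound list
1 | (R)-citronellic acid, (3R)-3,7-dimethyloct-6-enoic acid | OC(=O)C[C@H](C)CCC=C(C)C | starting material
2 | (R)-4-benzyl-1,3-oxazolidin-2-one | O=C1OC[C@@H](Cc2ccccc2)N1 | starting material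
3 | (3R)-3,7-dimethyloct-6-enoic pivalic anhydride | CC(C)(C)C(=O)OC(=O)C[C@H](C)CCC=C(C)C | intermediate (not isolated)
4 | (4R)-4-benzyl-3-[(3R)-3,7-dimethyloct-6-enoyl]-1,3-oxazolidin-2-one | O=C1OC[C@@H](Cc2ccccc2)N1C(=O)C[C@H](C)CCC=C(C)C | intermediate
5 | tert-butyl bromoacetate | BrCC(=O)OC(C)(C)C | starting material
6 | sodium (Z)-enolate of 4 | [Na+].[O-]/C(=C\[C@H](C)CCC=C(C)C)N1[C@H](Cc2ccccc2)COC1=O | intermediate (not isolated)
7 | tert-butyl (3R,4R)-3-{[(4R)-4-benzyl-2-oxo-1,3-oxazolidin-3-yl]carbonyl}-4,8-dimethylnon-7-enoate | O=C1OC[C@@H](Cc2ccccc2)N1C(=O)[C@H](CC(=O)OC(C)(C)C)[C@H](C)CCC=C(C)C | intermediate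
8 | tert-butyl (3R,4R)-3-[(ethylsulfanyl)carbonyl]-4,8-dimethylnon-7-enoate | CCSC(=O)[C@H](CC(=O)OC(C)(C)C)[C@H](C)CCC=C(C)C | intermediate
9 | methyl (2R)-3-hydroxy-2-methylpropanoate | OC[C@@H](C)C(=O)OC | starting material
10 | methyl (2R)-3-[(tert-butyldimethylsilyl)oxy]-2-methylpropanoate | CC(C)(C)[Si](C)(C)OC[C@@H](C)C(=O)OC | intermediate
11 | (2R)-3-[(tert-butyldimethylsilyl)oxy]-2-methylpropanal | CC(C)(C)[Si](C)(C)OC[C@@H](C)C=O | intermediate
12 | tert-butyldimethyl{[(2S)-2-methylbut-3-en-1-yl]oxy}silane | CC(C)(C)[Si](C)(C)OC[C@@H](C)C=C | intermediate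
13 | (3S)-4-bromo-3-methylbut-1-ene | BrC[C@@H](C)C=C | intermediate
14 | [(2S)-2-methylbut-3-en-1-yl]magnesium bromide | Br[Mg]C[C@@H](C)C=C | intermediate (not isolated)
15 | [(2S)-2-methylbut-3-en-1-yl]zinc chloride | Cl[Zn]C[C@@H](C)C=C | intermediate (not isolated)
16 | tert-butyl (3R,4R)-4,8-dimethyl-3-[(3R)-3-methylpent-4-enoyl]non-7-enoate | CC(C)(C)OC(=O)C[C@@H](C(=O)C[C@@H](C)C=C)[C@H](C)CCC=C(C)C | intermediate
17 | tert-butyl (3R,4R)-3-[(1R,3R)-1-hydroxy-3-methylpent-4-en-1-yl]-4,8-dimethylnon-7-enoate | CC(C)(C)OC(=O)C[C@@H]([C@H](O)C[C@@H](C)C=C)[C@H](C)CCC=C(C)C | intermediate (not isolated)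
18 | (4R,5R)-4-[(2R)-6-methylhept-5-en-2-yl]-5-[(2R)-2-methylbut-3-en-1-yl]oxolan-2-one | O=C1C[C@H]([C@H](C)CCC=C(C)C)[C@@H](C[C@@H](C)C=C)O1 | intermediate
19 | (E)-but-2-enal | C/C=C/C=O | starting material
20 | lithium enolate of 18 | [Li+].[O-]C1=C[C@H]([C@H](C)CCC=C(C)C)[C@@H](C[C@@H](C)C=C)O1 | intermediate (not isolated)
21 | (4S,5R)-3-[(2E)-1-hydroxybut-2-en-1-yl]-4-[(2R)-6-methylhept-5-en-2-yl]-5-[(2R)-2-methylbut-3-en-1-yl]oxolan-2-one | O=C1C(C(O)/C=C/C)[C@H]([C@H](C)CCC=C(C)C)[C@@H](C[C@@H](C)C=C)O1 | intermediate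
22 | (4S,5R)-3-[(2E)-but-2-enoyl]-4-[(2R)-6-methylhept-5-en-2-yl]-5-[(2R)-2-methylbut-3-en-1-yl]oxolan-2-one | O=C1C(C(=O)/C=C/C)[C@H]([C@H](C)CCC=C(C)C)[C@@H](C[C@@H](C)C=C)O1 | intermediate
23 | sodium (Z)-enolate of 22 | [Na+].O=C1/C(=C(\[O-])/C=C/C)[C@H]([C@H](C)CCC=C(C)C)[C@@H](C[C@@H](C)C=C)O1 | intermediate (not isolated)
24 | (1Z,2E)-1-{(4S,5R)-4-[(2R)-6-methylhept-5-en-2-yl]-5-[(2R)-2-methylbut-3-en-1-yl]-2-oxooxolan-3-ylidene}but-2-en-1-yl trifluoromethanesulfonate | O=C1/C(=C(\OS(=O)(=O)C(F)(F)F)/C=C/C)[C@H]([C@H](C)CCC=C(C)C)[C@@H](C[C@@H](C)C=C)O1 | intermediate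
25 | lactol of 24: (1Z,2E)-1-{(4S,5R)-2-hydroxy-4-[(2R)-6-methylhept-5-en-2-yl]-5-[(2R)-2-methylbut-3-en-1-yl]oxolan-3-ylidene}but-2-en-1-yl trifluoromethanesulfonate | OC1/C(=C(\OS(=O)(=O)C(F)(F)F)/C=C/C)[C@H]([C@H](C)CCC=C(C)C)[C@@H](C[C@@H](C)C=C)O1 | intermediate (not isolated)
26 | (2E,4Z,6S,7R,9R)-7-hydroxy-5-(hydroxymethyl)-9-methyl-6-[(2R)-6-methylhept-5-en-2-yl]undeca-2,4,10-trien-4-yl trifluoromethanesulfonate | OC/C(=C(\OS(=O)(=O)C(F)(F)F)/C=C/C)[C@@H]([C@H](O)C[C@@H](C)C=C)[C@H](C)CCC=C(C)C | intermediate
27 | 4-[(3R,5R,6S,7R)-5-hydroxy-3,7,11-trimethyldodeca-1,10-dien-6-yl]-3-[(1E)-prop-1-en-1-yl]furan-2(5H)-one | O=C1OCC([C@@H]([C@H](O)C[C@@H](C)C=C)[C@H](C)CCC=C(C)C)=C1/C=C/C | intermediate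
28 | (3R,5R,6S,7R)-3,7,11-trimethyl-6-{5-oxo-4-[(1E)-prop-1-en-1-yl]-2,5-dihydrofuran-3-yl}dodeca-1,10-dien-5-yl acetate | O=C1OCC([C@@H]([C@H](OC(C)=O)C[C@@H](C)C=C)[C@H](C)CCC=C(C)C)=C1/C=C/C | intermediate
29 | (4S,5R,7R,8Z)-7-methyl-4-[(2R)-6-methylhept-5-en-2-yl]-1-oxo-1,3,4,5,6,7-hexahydrocycloocta[c]furan-5-yl acetate | CC(=O)O[C@@H]1C[C@@H](C)/C=C\C2=C(COC2=O)[C@@H]1[C@H](C)CCC=C(C)C | intermediate
30 | C4–C6 cyclopropane of 29, cyclopropane CH2 anti to the C3 methyl (1R,3R,4S,6S,11S,12R) | CC(=O)O[C@@H]1C[C@@H](C)[C@@H]2C[C@@H]2C2=C(COC2=O)[C@@H]1[C@H](C)CCC=C(C)C | intermediate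
31 | CNP0205234.1, tertiary allylic hydroperoxide of 30 with E C14=C15 alkene | CC(=O)O[C@@H]1C[C@@H](C)[C@@H]2C[C@@H]2C2=C(COC2=O)[C@@H]1[C@H](C)C/C=C/C(C)(C)OO | target

Total step count: 18. Longest linear sequence: 15 steps (9 → 31, steps 4 to 18).

Steps most likely to fail

1. Step 16 (ring-closing metathesis). What may go wrong: intermolecular metathesis (oligomerisation) outruns closure of the eight-membered ring, or the catalyst is drawn onto the trisubstituted side-chain alkene. Fallback: the ring is closed earlier, on β-keto lactone 22, where the five-membered lactone ties C8 and C1, the two carbons that carry the olefin arms, into one small ring (C8 epimerises freely to the cis arrangement). Ring-closing metathesis of 22 under the conditions of step 16 should give the bridged keto lactone F1. NaH and PhNTf2 should then give the bicyclic dienyl triflate F2, whose C7=C8 geometry is dictated by the ring. i-Bu2AlH should open the lactone to the cyclic triflate diol F3. The carbonylation of step 14 then annulates the butenolide onto the preformed ring to give the hydroxy butenolide F4, and acetylation as in step 15 comes back at 29.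

2. Step 17 (cyclopropanation). What may go wrong: poor facial selectivity of methylene transfer, or slow transfer to an alkene that is conjugated with the butenolide. Fallback: delivery is directed by the C1 hydroxyl instead of relying on steric control. Setting out from 27, ring-closing metathesis of the free alcohol under the conditions of step 16 should give the hydroxy butenolide F4. A hydroxyl-directed Simmons–Smith reaction (Et2Zn, CH2I2, CH2Cl2, 0 °C) should place the methylene on the face of the C1–OH, which is the required face, to give the cyclopropyl alcohol F5. Acetylation as in step 15 comes back at 30.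

3. Step 18 (ene reaction). What may go wrong: poor regioselectivity of hydrogen abstraction, so that much of the material is diverted to the secondary hydroperoxide with an isopropenyl terminus. Fallback: a stepwise, regiodefined transposition. Setting out from 30, m-CPBA (CH2Cl2, 0 °C) should epoxidise only the trisubstituted side-chain alkene to give the epoxide F6. PhSeNa (from PhSeSePh and NaBH4, EtOH) should open it at the secondary carbon to give the hydroxy selenide F7. Oxidation with H2O2 and syn elimination away from the carbinol carbon should give the (E)-allylic tertiary alcohol F8. Acid-catalysed exchange of the tertiary allylic hydroxyl for hydroperoxide (50% H2O2, cat. H2SO4, Et2O, 0 °C) comes back at 31.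

Further compounds
F1 | step 16 | bridged β-keto lactone from ring-closing metathesis of 22 (C8 configuration fixed by the bridge) | O=C1O[C@@H]2C[C@@H](C)/C=C\C(=O)C1[C@@H]2[C@H](C)CCC=C(C)C
F2 | step 16 | bicyclic dienyl triflate lactone | O=C1O[C@@H]2C[C@@H](C)/C=C\C(OS(=O)(=O)C(F)(F)F)=C1/[C@@H]2[C@H](C)CCC=C(C)C
F3 | step 16 | cyclooctadienyl triflate diol | O[C@@H]1C[C@@H](C)/C=C\C(OS(=O)(=O)C(F)(F)F)=C(CO)/[C@@H]1[C@H](C)CCC=C(C)C
F4 | step 16 | hydroxy butenolide, deacetyl-29 | O[C@@H]1C[C@@H](C)/C=C\C2=C(COC2=O)[C@@H]1[C@H](C)CCC=C(C)C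
F5 | step 17 | cyclopropyl alcohol, deacetyl-30 | O[C@@H]1C[C@@H](C)[C@@H]2C[C@@H]2C2=C(COC2=O)[C@@H]1[C@H](C)CCC=C(C)C
F6 | step 18 | side-chain epoxide of 30 (epimers at the epoxide CH) | CC(=O)O[C@@H]1C[C@@H](C)[C@@H]2C[C@@H]2C2=C(COC2=O)[C@@H]1[C@H](C)CCC3OC3(C)C
F7 | step 18 | β-hydroxy phenyl selenide | CC(=O)O[C@@H]1C[C@@H](C)[C@@H]2C[C@@H]2C2=C(COC2=O)[C@@H]1[C@H](C)CCC([Se]c3ccccc3)C(C)(C)O
F8 | step 18 | (E)-allylic tertiary alcohol | CC(=O)O[C@@H]1C[C@@H](C)[C@@H]2C[C@@H]2C2=C(COC2=O)[C@@H]1[C@H](C)C/C=C/C(C)(C)O
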